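**Retrosynthetic overview**
- The last step frees all eight phenols from the fully methylated bis-lactone, an octamethyl ether with two methoxy groups on half A, four on half B and one on each 4-aryl group.
- The strategy rests on one feature: C2–C3–C3'–C2' are the four carbons of succinic acid, and C4 and C4' are doubly benzylic CH carbons ortho to the lactone oxygens O1 and O1'. Each lactone ring O1–C2–C3–C4–C4a–C8a is therefore cut across C3–C4 and O1–C2 into a succinyl enolate (C2=C3) and an o-quinone methide (C4=C4a–C8a=O1).
- Ring order: the 5,7-dioxygenated lactone ring (half A) is annulated first onto one CH2–CO end of tert-butyl 4-nitrophenyl succinate. After an ester switch, the 5,6,7,8-tetraoxygenated lactone ring (half B) is annulated onto the other end. The C3–C3' bond and all benzene rings are bought.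
- Each annulation uses a single enantiomer of an aminoindanol triazolylidene. The o-quinone methides come from racemic o-hydroxybenzhydryl sulfones, made from two salicylaldehydes and one batch of 4-methoxyphenylmagnesium bromide.

Key step: step 13

Assumption: the sense of induction in step 13 is taken from the usual model in which the indane shields one face of the Z azolium enolate. On that basis the (5aS,10bR) enantiomer of cis-2-mesityl-5a,10b-dihydro-4H,6H-indeno[2,1-b][1,2,4]triazolo[4,3-d][1,4]oxazin-2-ium chloride ("the triazolium chloride") is written for that annulation, and the (5aR,10bS) salt would replace it if the sense proves opposite. For step 5 the catalyst enantiomer is chosen to deliver the (3R,4R) lactone, and its sense is to be confirmed on 9.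

Remark: primed locants denote the tetraoxygenated half B. C3 is labelled R in the mono-lactones 9, 17 and 18 and S in 20 and 21 only because the substituent priorities change; the centre is not inverted.

**Route**

Step 1
Reactants: 1 4-bromoanisole
Product: 2 4-methoxyphenylmagnesium bromide (titrated THF stock solution, kept under Ar)
Conditions: Mg turnings (1.2 equiv), I2 (one crystal), THF, 40 °C to reflux, then rt; titrated; one batch serves steps 2 and 9
Reagents that add atoms: magnesium, [Mg]
Why: Grignard formation by insertion of magnesium metal into the aryl C–Br bond, with the methoxy group inert; the THF solution is stable under argon, so a single batch can supply both later additions.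

Step 2
Reactants: 3 2-hydroxy-4,6-dimethoxybenzaldehyde; 2 4-methoxyphenylmagnesium bromide
Product: 4 rac-2-[hydroxy(4-methoxyphenyl)methyl]-3,5-dimethoxyphenol
Conditions: 2 (2.5 equiv, stock solution from step 1), 3, THF, 0 °C to rt; pH 7 phosphate buffer quench; crude 4 used at once
Reagents that add atoms: none
Why: Grignard addition to the aldehyde after the first equivalent of 2 has turned the phenol into its magnesium phenoxide, which chelates the carbonyl; the new benzhydryl centre is racemic and is erased later, so it needs no control.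

Step 3
Reactants: 4 rac-2-[hydroxy(4-methoxyphenyl)methyl]-3,5-dimethoxyphenol
Product: 5 rac-3,5-dimethoxy-2-[(4-methoxyphenyl)(4-methylbenzenesulfonyl)methyl]phenol (sulfone A)
Conditions: p-TolSO2H (1.5 equiv, freshly liberated), CH2Cl2 (dilute), 0 °C to rt
Reagents that add atoms: p-toluenesulfinic acid, Cc1ccc(cc1)S(=O)O
Why: Acid-promoted SN1-type sulfinate exchange, in which the strongly stabilised benzhydryl cation (protonated o-quinone methide) is captured at sulfur by excess sulfinate faster than by the electron-rich ring of a second molecule, giving the sulfone as a storable o-quinone methide precursor.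

Step 4
Reactants: 6 mono-tert-butyl succinate
Product: 7 tert-butyl 4-nitrophenyl succinate
Conditions: 4-nitrophenol (1.1 equiv), DCC (1.1 equiv), DMAP (5 mol %), CH2Cl2, 0 °C to rt
Reagents that add atoms: 4-nitrophenol, O=[N+]([O-])c1ccc(O)cc1
Why: Steglich esterification of the free acid end, leaving the tert-butyl ester as the inert end and the 4-nitrophenyl ester as the acyl donor for the carbene.

Step 5
Reactants: 5 sulfone A; 7 tert-butyl 4-nitrophenyl succinate
Product: 9 tert-butyl 2-[(3R,4R)-5,7-dimethoxy-4-(4-methoxyphenyl)-2-oxochroman-3-yl]acetate, via o-quinone methide A 8 (not isolated)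
Conditions: 7 (1.5 equiv), the triazolium chloride (15 mol %, the enantiomer that gives (3R,4R)-9), Cs2CO3 (2.5 equiv), 4 Å MS, THF, 0 °C to rt; 5 (1.0 equiv) added slowly; pH 7 buffer quench
Reagents that add atoms: none
Why: Known carbene-catalysed azolium enolate/o-quinone methide formal [4+2] annulation (hetero-Diels–Alder type Michael addition–lactonisation), in which the carbene displaces 4-nitrophenoxide from 7, the acyl azolium is deprotonated at its own CH2 (not at the CH2 of the tert-butyl ester) to the Z enolate, Cs2CO3 expels sulfinate from 5 to give 8, and endo addition on the enolate face left open by the indane followed by 6-exo-trig O-acylation should set C3 and C4 together as the 3,4-cis (3R,4R) pair.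

Step 6
Reactants: 10 1,2,3,4-tetramethoxybenzene
Product: 11 2,3,4,5-tetramethoxybenzaldehyde
Conditions: Cl2CHOMe (1.5 equiv), TiCl4 (2 equiv), CH2Cl2, 0 °C; ice-water
Reagents that add atoms: dichloromethyl methyl ether (formyl carbon), COC(Cl)Cl; water (carbonyl oxygen on hydrolysis), O
Why: Rieche formylation, an electrophilic aromatic substitution at one of the two equivalent free positions, each ortho and para to methoxy groups, so a single regioisomer should form.

Step 7
Reactants: 11 2,3,4,5-tetramethoxybenzaldehyde
Product: 13 2,3,4,5-tetramethoxyphenol, via 2,3,4,5-tetramethoxyphenyl formate 12 (not isolated)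
Conditions: 30% aq H2O2 (1.3 equiv), H2SO4 (cat.), MeOH, rt
Reagents that add atoms: hydrogen peroxide, OO
Why: Acid-catalysed Dakin (Baeyer–Villiger type) oxidation, in which the electron-rich aryl group with ortho and para methoxy donors migrates to oxygen and the aryl formate is methanolysed in the same pot.

Step 8
Reactants: 13 2,3,4,5-tetramethoxyphenol
Product: 14 2-hydroxy-3,4,5,6-tetramethoxybenzaldehyde
Conditions: MgCl2 (1.5 equiv), Et3N (3.75 equiv), (CH2O)n (7 equiv), MeCN, reflux; 1 M HCl work-up
Reagents that add atoms: formaldehyde (as paraformaldehyde), C=O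
Why: Magnesium-mediated ortho-formylation (Casnati–Skattebøl), in which the magnesium phenoxide delivers formaldehyde to the only free ring carbon and a second formaldehyde oxidises the benzylic alkoxide to the aldehyde.

Step 9
Reactants: 14 2-hydroxy-3,4,5,6-tetramethoxybenzaldehyde; 2 4-methoxyphenylmagnesium bromide
Product: 15 rac-2-[hydroxy(4-methoxyphenyl)methyl]-3,4,5,6-tetramethoxyphenol
Conditions: 2 (2.5 equiv, stock solution from step 1), 14, THF, 0 °C to rt; pH 7 buffer quench; crude 15 used at once
Reagents that add atoms: none
Why: Grignard addition to the chelated magnesium phenoxide aldehyde as in step 2, giving a racemic benzhydrol whose centre is erased later.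

Step 10
Reactants: 15 rac-2-[hydroxy(4-methoxyphenyl)methyl]-3,4,5,6-tetramethoxyphenol
Product: 16 rac-2,3,4,5-tetramethoxy-6-[(4-methoxyphenyl)(4-methylbenzenesulfonyl)methyl]phenol (sulfone B)
Conditions: p-TolSO2H (1.5 equiv), CH2Cl2, 0 °C to rt
Reagents that add atoms: p-toluenesulfinic acid, Cc1ccc(cc1)S(=O)O
Why: The same SN1-type sulfinate exchange as in step 3, here without competing ring alkylation because the phenol ring is fully substituted.

Step 11
Reactants: 9 tert-butyl 2-[(3R,4R)-5,7-dimethoxy-4-(4-methoxyphenyl)-2-oxochroman-3-yl]acetate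
Product: 17 2-[(3R,4R)-5,7-dimethoxy-4-(4-methoxyphenyl)-2-oxochroman-3-yl]acetic acid
Conditions: TFA/CH2Cl2 (1:4), Et3SiH (3 equiv), 0 °C to rt; toluene co-evaporation
Reagents that add atoms: none
Why: Acidolysis of the tert-butyl ester with triethylsilane as scavenger for the tert-butyl cation so that the electron-rich rings are not alkylated, while the aryl lactone and the cis C3/C4 centres are inert to acid.

Step 12
Reactants: 17 2-[(3R,4R)-5,7-dimethoxy-4-(4-methoxyphenyl)-2-oxochroman-3-yl]acetic acid
Product: 18 4-nitrophenyl 2-[(3R,4R)-5,7-dimethoxy-4-(4-methoxyphenyl)-2-oxochroman-3-yl]acetate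
Conditions: 4-nitrophenol (1.2 equiv), DCC (1.1 equiv), CH2Cl2, 0 °C to rt, no amine base
Reagents that add atoms: 4-nitrophenol, O=[N+]([O-])c1ccc(O)cc1
Why: Carbodiimide active-ester formation without base, so the C3–H alpha to the lactone carbonyl never meets a base and the cis relationship is kept.

Step 13
Reactants: 18 4-nitrophenyl ester of the half A lactone acetic acid; 16 sulfone B
Product: 20 (3S,3'S,4R,4'R)-5,5',6',7,7',8'-hexamethoxy-4,4'-bis(4-methoxyphenyl)-[3,3'-bichromane]-2,2'-dione, via o-quinone methide B 19 (not isolated)
Conditions: 18 (1.0 equiv), the (5aS,10bR) triazolium chloride (20 mol %), Cs2CO3 (2.3 equiv), 4 Å MS, THF, −20 °C to rt; 16 (1.3 equiv) added slowly; pH 7 buffer quench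
Reagents that add atoms: none
Why: The carbene displaces 4-nitrophenoxide from 18 to give an acyl azolium whose CH2 is deprotonated to the Z azolium enolate, while Cs2CO3 eliminates p-toluenesulfinate from 16 to give methide 19; the enolate carbon adds to the methide carbon (C3'–C4' bond) and the phenoxide so formed acylates on the azolium (O1'–C2' bond), releasing the catalyst. This is the known carbene-catalysed azolium enolate/o-quinone methide formal [4+2] annulation that gives cis-3,4-disubstituted dihydrocoumarins, applied here to a beta-branched ester that already carries the half A lactone. The tetramethoxy lactone ring O1'–C2'–C3'–C4'–C4a'–C8a' closes by 6-exo-trig acyl substitution of the aryloxide on the acyl azolium, which overall equals an endo [4+2] across C2'=C3' and C4'=C4a'–C8a'=O1'. C3' is set by the triazolylidene, whose indane leaves one enolate face open, and C4' by the endo approach of the E methide to the Z enolate, which places the aryl group cis to the C3' substituent; using the (5aS,10bR) catalyst enantiomer should give the like (3S,4R,3'S,4'R) pairing. The step needs catalyst control over the resident C3/C4 centres, cis selectivity, and activation of the unhindered 4-nitrophenyl ester in preference to the hindered aryl lactone; the better leaving group and the higher acidity of the acyl azolium CH2 compared with the tertiary lactone C3–H secure the last point, and a lactone opened by the carbene would reclose to the same six-membered ring. The racemic centre of 16 disappears in 19, and slow addition of 16 keeps the methide concentration low.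

Step 14
Reactants: 20 cis,cis octamethyl ether
Product: 21 (3S,3'S,4R,4'R)-5,5',6',7,7',8'-hexahydroxy-4,4'-bis(4-hydroxyphenyl)-[3,3'-bichromane]-2,2'-dione (CNP0064734.1)
Conditions: BBr3 (16 equiv), CH2Cl2, −78 °C to rt, Ar; degassed ice-water quench, EtOAc extraction, Sephadex LH-20 (degassed MeOH), no base
Reagents that add atoms: none
Why: Lewis acid ether cleavage, in which BBr3 coordinates each methoxy oxygen and bromide removes the methyl group by SN2, while the aryl lactones and the four C–H stereocentres should be untouched under acidic conditions; the base-free, oxygen-free work-up protects the cis centres and the 5,6,7,8-tetrahydroxy ring.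

**Compound list**
1 | 4-bromoanisole | COc1ccc(Br)cc1 | starting material
2 | 4-methoxyphenylmagnesium bromide | COc1ccc([Mg]Br)cc1 | intermediate
3 | 2-hydroxy-4,6-dimethoxybenzaldehyde | COc1cc(O)c(C=O)c(OC)c1 | starting material
4 | rac-2-[hydroxy(4-methoxyphenyl)methyl]-3,5-dimethoxyphenol | COc1ccc(C(O)c2c(O)cc(OC)cc2OC)cc1 | intermediate
5 | rac-3,5-dimethoxy-2-[(4-methoxyphenyl)(4-methylbenzenesulfonyl)methyl]phenol (sulfone A) | COc1ccc(C(c2c(O)cc(OC)cc2OC)S(=O)(=O)c2ccc(C)cc2)cc1 | intermediate
6 | mono-tert-butyl succinate | CC(C)(C)OC(=O)CCC(=O)O | starting material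
7 | tert-butyl 4-nitrophenyl succinate | CC(C)(C)OC(=O)CCC(=O)Oc1ccc([N+](=O)[O-])cc1 | intermediate
8 | o-quinone methide A, (6E)-3,5-dimethoxy-6-[(4-methoxyphenyl)methylidene]cyclohexa-2,4-dien-1-one | O=C1C=C(OC)C=C(OC)/C1=C\c1ccc(OC)cc1 | intermediate (not isolated)
9 | tert-butyl 2-[(3R,4R)-5,7-dimethoxy-4-(4-methoxyphenyl)-2-oxochroman-3-yl]acetate (cis) | O=C1Oc2cc(OC)cc(OC)c2[C@@H](c2ccc(OC)cc2)[C@H]1CC(=O)OC(C)(C)C | intermediate
10 | 1,2,3,4-tetramethoxybenzene | COc1ccc(OC)c(OC)c1OC | starting material
11 | 2,3,4,5-tetramethoxybenzaldehyde | COc1cc(C=O)c(OC)c(OC)c1OC | intermediate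
12 | 2,3,4,5-tetramethoxyphenyl formate | COc1cc(OC=O)c(OC)c(OC)c1OC | intermediate (not isolated)
13 | 2,3,4,5-tetramethoxyphenol | COc1cc(O)c(OC)c(OC)c1OC | intermediate
14 | 2-hydroxy-3,4,5,6-tetramethoxybenzaldehyde | COc1c(O)c(C=O)c(OC)c(OC)c1OC | intermediate
15 | rac-2-[hydroxy(4-methoxyphenyl)methyl]-3,4,5,6-tetramethoxyphenol | COc1ccc(C(O)c2c(O)c(OC)c(OC)c(OC)c2OC)cc1 | intermediate
16 | rac-2,3,4,5-tetramethoxy-6-[(4-methoxyphenyl)(4-methylbenzenesulfonyl)methyl]phenol (sulfone B) | COc1ccc(C(c2c(O)c(OC)c(OC)c(OC)c2OC)S(=O)(=O)c2ccc(C)cc2)cc1 | intermediate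
17 | 2-[(3R,4R)-5,7-dimethoxy-4-(4-methoxyphenyl)-2-oxochroman-3-yl]acetic acid (cis) | O=C1Oc2cc(OC)cc(OC)c2[C@@H](c2ccc(OC)cc2)[C@H]1CC(=O)O | intermediate
18 | 4-nitrophenyl 2-[(3R,4R)-5,7-dimethoxy-4-(4-methoxyphenyl)-2-oxochroman-3-yl]acetate (cis) | O=C1Oc2cc(OC)cc(OC)c2[C@@H](c2ccc(OC)cc2)[C@H]1CC(=O)Oc1ccc([N+](=O)[O-])cc1 | intermediate
19 | o-quinone methide B, (6E)-2,3,4,5-tetramethoxy-6-[(4-methoxyphenyl)methylidene]cyclohexa-2,4-dien-1-one | O=C1C(OC)=C(OC)C(OC)=C(OC)/C1=C\c1ccc(OC)cc1 | intermediate (not isolated)
20 | (3S,3'S,4R,4'R)-5,5',6',7,7',8'-hexamethoxy-4,4'-bis(4-methoxyphenyl)-[3,3'-bichromane]-2,2'-dione (cis,cis octamethyl ether) | O=C1Oc2cc(OC)cc(OC)c2[C@@H](c2ccc(OC)cc2)[C@H]1[C@H]1C(=O)Oc2c(OC)c(OC)c(OC)c(OC)c2[C@H]1c1ccc(OC)cc1 | intermediate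
21 | (3S,3'S,4R,4'R)-5,5',6',7,7',8'-hexahydroxy-4,4'-bis(4-hydroxyphenyl)-[3,3'-bichromane]-2,2'-dione, CNP0064734.1 | O=C1Oc2cc(O)cc(O)c2[C@@H](c2ccc(O)cc2)[C@H]1[C@H]1C(=O)Oc2c(O)c(O)c(O)c(O)c2[C@H]1c1ccc(O)cc1 | target

**Step count and risks**

Total step count: 14. Longest linear sequence: 8 steps (1, 2, 3, 5, 11, 12, 13, 14); the half B branch from 10 (6, 7, 8, 9, 10, 13, 14) is 7 steps.

Steps most likely to fail:

1. Step 13 (key step). Enolisation of the hindered, beta-branched acyl azolium and capture of the fully substituted methide 19 may both be slow. The methide would then be consumed by 4-nitrophenoxide or by self-addition, and long exposure to carbonate and carbene could erode the resident C3 centre or let substrate control override the catalyst, giving low conversion and mixed diastereomers.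
 Fallback (reversed ring order): it sets out from sulfone 16 and ester 7 and returns at 20. Under the conditions of step 5, with catalyst of the appropriate handedness, 16 and 7 should give, through 19, tert-butyl 2-[(3R,4R)-5,6,7,8-tetramethoxy-4-(4-methoxyphenyl)-2-oxochroman-3-yl]acetate F1, so the hindered methide meets the small succinate enolate. TFA/Et3SiH in CH2Cl2 gives 2-[(3R,4R)-5,6,7,8-tetramethoxy-4-(4-methoxyphenyl)-2-oxochroman-3-yl]acetic acid F2. DCC and 4-nitrophenol without base give 4-nitrophenyl 2-[(3R,4R)-5,6,7,8-tetramethoxy-4-(4-methoxyphenyl)-2-oxochroman-3-yl]acetate F3. F3 is then annulated with the less hindered sulfone 5 (through 8) with the (5aS,10bR) triazolium chloride and Cs2CO3, which should give 20.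

2. Step 5. The 3-methoxy group next to the methide carbon may weaken the E preference of methide 8, causing loss of cis and facial selectivity; the unsubstituted, nucleophilic ring positions of 5 and 8 may also undergo Friedel–Crafts-type self-alkylation.
 Fallback (conjugate arylation, alkylation, kinetic protonation; no o-quinone methide): it sets out from Grignard reagent 2 and returns at 9. Reagent 2 is quenched with B(OMe)3 at −78 °C and then aqueous HCl to give 4-methoxyphenylboronic acid F4. Hayashi–Miyaura 1,4-addition of F4 to purchased 5,7-dimethoxycoumarin F5 (Rh(acac)(C2H4)2, the SEGPHOS enantiomer that delivers the 4R adduct, dioxane/H2O, 60 °C) should give (4R)-5,7-dimethoxy-4-(4-methoxyphenyl)chroman-2-one F6. LiN(SiMe3)2 in THF at −78 °C followed by tert-butyl bromoacetate alkylates anti to the aryl group to give tert-butyl 2-[(3S,4R)-5,7-dimethoxy-4-(4-methoxyphenyl)-2-oxochroman-3-yl]acetate F7 (3,4-trans). A second deprotonation with LiN(SiMe3)2 at −78 °C and a quench with 2,6-di-tert-butyl-4-methylphenol protonates the lactone enolate on the face away from the pseudoaxial 4-aryl group, which should give cis 9.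

3. Step 14. Cleavage of the eight ethers may be incomplete (those flanking C4 and C4' are hindered), and the freed 5,6,7,8-tetrahydroxy ring may oxidise in air during isolation, leaving partially methylated and quinoid material that cannot be separated as free phenols.
 Fallback (capture, purify, release): it sets out from 20 and returns at 21. After BBr3 treatment as in step 14 and evaporation from MeOH, the crude phenol mixture is acetylated at once (Ac2O, pyridine, CH2Cl2, 0 °C, Ar) to the air-stable (3S,3'S,4R,4'R)-octaacetate of 21 F8. F8 is purified on silica, and under-cleaved material is returned to BBr3. Degassed HCl in MeOH (from AcCl/MeOH, 0 °C to rt) then removes the unhindered acetates by transesterification, and evaporation of the volatile by-products should leave 21. The hindered lactones should survive; one that opens to a methyl ester would reclose on concentration from acid, and either ortho oxygen of each ring gives the same lactone.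

**Further compounds**
F1 | step 13 | tert-butyl 2-[(3R,4R)-5,6,7,8-tetramethoxy-4-(4-methoxyphenyl)-2-oxochroman-3-yl]acetate (cis) | CC(C)(C)OC(=O)C[C@H]1C(=O)Oc2c(OC)c(OC)c(OC)c(OC)c2[C@H]1c1ccc(OC)cc1
F2 | step 13 | 2-[(3R,4R)-5,6,7,8-tetramethoxy-4-(4-methoxyphenyl)-2-oxochroman-3-yl]acetic acid (cis) | OC(=O)C[C@H]1C(=O)Oc2c(OC)c(OC)c(OC)c(OC)c2[C@H]1c1ccc(OC)cc1
F3 | step 13 | 4-nitrophenyl 2-[(3R,4R)-5,6,7,8-tetramethoxy-4-(4-methoxyphenyl)-2-oxochroman-3-yl]acetate (cis) | O=[N+]([O-])c1ccc(OC(=O)C[C@H]2C(=O)Oc3c(OC)c(OC)c(OC)c(OC)c3[C@H]2c2ccc(OC)cc2)cc1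
F4 | step 5 | 4-methoxyphenylboronic acid | COc1ccc(B(O)O)cc1
F5 | step 5 | 5,7-dimethoxycoumarin | COc1cc(OC)c2ccc(=O)oc2c1
F6 | step 5 | (4R)-5,7-dimethoxy-4-(4-methoxyphenyl)chroman-2-one | O=C1Oc2cc(OC)cc(OC)c2[C@@H](c2ccc(OC)cc2)C1
F7 | step 5 | tert-butyl 2-[(3S,4R)-5,7-dimethoxy-4-(4-methoxyphenyl)-2-oxochroman-3-yl]acetate (trans) | O=C1Oc2cc(OC)cc(OC)c2[C@@H](c2ccc(OC)cc2)[C@@H]1CC(=O)OC(C)(C)C
F8 | step 14 | (3S,3'S,4R,4'R)-octaacetate of 21 | O=C1Oc2cc(OC(C)=O)cc(OC(C)=O)c2[C@@H](c2ccc(OC(C)=O)cc2)[C@H]1[C@H]1C(=O)Oc2c(OC(C)=O)c(OC(C)=O)c(OC(C)=O)c(OC(C)=O)c2[C@H]1c1ccc(OC(C)=O)cc1
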